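## Structural features

Sarothralin is a dimeric acylphloroglucinol: an aromatic ring A and a dearomatised, enolised cyclohexadienone ring B are joined by one methylene bridge, and an unsubstituted phenyl ring is attached to ring A through a ketone. Ring A carries the benzoyl group on C1, free hydroxyls on C2 and C4, the bridge carbon on C3, hydrogen on C5 and a 3-methylbut-2-enyl (prenyl) ether on C6. Ring B is an isobutyrylfilicinic acid unit with a gem-dimethyl carbon, an isobutyryl group and two enolic hydroxyls, drawn as one of several interconverting enol tautomers. There is no stereocenter and no stereogenic double bond, so no stereocenters stand next to each other and nothing has to be controlled in that respect. The fragile groups are the aryl prenyl ether (sensitive to Lewis and Brønsted acids and to strong oxidants), the doubly activated methylene bridge (easily over-oxidised) and the acidic β-triketone of ring B. The real difficulty is regiochemical: of the three phenolic oxygens of ring A only O6, para to C3 and ortho to C1, is alkylated. The key step exploits this: a ring synthesis that delivers O6 free and O2 and O4 masked, with the future bridge carbon on C3 and hydrogens on the equivalent positions C1 and C5, fixes the prenylation site and leaves a single outcome for introducing the benzoyl group.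

## Logic of the disconnections

**28 ⇒ 22 + 26.** The bond cut joins the bridge carbon to C1' of ring B. The ring B carbon is the nucleophilic position of an acidic enol, and the bridge carbon can stay on ring A as a methyl group and be raised to the electrophilic level as 27. The gain is convergence: two halves of similar size, each fully substituted. The forward step must oxidise that one methyl group without harming the prenyl ether, 26 or the new bridge of 28.

**26 ⇒ 25 ⇒ 23 + 24.** The two C–CH3 bonds at the quaternary carbon of ring B are cut, then the ring-to-acyl bond. Ring B thus comes from a symmetric triol and an acid chloride. The forward steps need a mono-acylation and a double C-methylation at one carbon that stops before a third methyl enters.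

**22 ⇒ 21 ⇒ 19 (through 20).** After the two O–Si bonds, the C1–carbonyl bond is cut to aryl anion 20 and a benzoyl donor. A Lewis-acid acylation would not spare the prenyl ether, whereas an aryllithium at −78 °C does. The third ring and the ketone are removed. The forward step needs 20 to acylate faster than its ortho silyl group migrates from oxygen to carbon.

**19 ⇒ 17 + 18 ⇒ 16.** The O6–CH2 bond is cut, then the C1–Br bond. Bromine must enter before the alkene is present, and in 16 the two open ring positions, both ortho to the only free hydroxyl, are equivalent. The result is a symmetric phenol whose free oxygen is exactly the one to be alkylated. The forward steps need mono-bromination and O-alkylation without loss of the silyl ethers.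

**16 ⇒ 7 + 11.** The bonds cut are C5–C6 and C3–C4, which join the two-carbon unit 11 to the four-carbon unit 7; C1–C6 is the bond of 7 that opens and is re-formed. This cut makes ring A with its oxygens already differentiated: O6 comes from the ketene carbonyl and is free, O2 and O4 are silylated. A hexasubstituted arene becomes two small achiral fragments that share one silyl group. The forward step needs a single orientation of the ketene–alkyne union and thermal opening of the donor-substituted 7.

**7 ⇒ 5 + 6 ⇒ 4 ⇒ 2 + 3 ⇒ 1.** The O–Si bond is cut, then the enol ether C–O bond, then the two ring bonds made by ketene–alkyne cycloaddition, then HCl from 1. The gain is three commodity reagents. The cycloaddition places the methyl on C4 of 4, so hydrolysis and re-enolisation must move the double bond to the methyl-bearing carbon before silylation.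

**11 ⇒ 10 + 6 ⇒ 9 ⇒ 8.** The O–Si bond is cut, then the alkyne is traced to the formyl carbon of 8 and a one-carbon carbenoid. The forward step needs O-silylation rather than C-silylation of 10, which the bulk of 6 should favour.

## Other disconnections considered

Alternative 1: The cut removes together the C1–carbonyl bond and the C6–O bond of ring A, tracing the ortho-hydroxy ketone to aryne A3 (spanning C1 and C6) and benzoic acid A4.
- Forward: fluoride would release A3 from silyl triflate A2. The carboxylate oxygen of A4 should add to C6, the aryl anion at C1 (next to the C2 acetal oxygen) should attack the carbonyl carbon, and collapse of the four-membered intermediate should give ketone A1 with O6 free and O2, O4 protected.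
- In favour: the benzoyl group and the single free hydroxyl arrive together under mild, non-acidic conditions. On this point the alternative is better than the chosen plan, which spends steps 6 and 8 on the ketone. The differentiation of O6 is equal to that of the chosen plan, and prenylation and deprotection of A1 would converge on 22.
- Against: A2 is a fully substituted benzene that must be prepared by site-selective protection, ortho-silylation and triflation of an aromatic starting material, so the regiochemical problem moves into the precursor. The direction of addition rests on distortion of A3 by one flanking alkoxy group. Protonation of the aryl anion before acyl transfer would stop at O-arylation. The two methoxymethyl ethers must later be removed with acid next to the prenyl ether, where the chosen plan uses fluoride.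
- Comparison: structurally the alternative decorates a purchased ring, the chosen plan builds it. Mechanistically it is a polar insertion with a regiochemical question, against a pericyclic cascade oriented by the polarity of the ynol ether. In step count the two are expected to be close, the shorter end being offset by the longer way to A2.

Alternative 2: The cut is the C4'–C5' bond of ring B, between the ring carbonyl next to the quaternary carbon and the carbon bearing the isobutyryl group.
- Forward: base would deprotonate the 1,3-diketone methylene of open-chain triketo ester A6, and the carbanion would attack the ester carbon (Dieckmann condensation) to close ring B as A5, with gem-dimethyl group, bridge and a symmetric protected ring A in place.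
- In favour: the quaternary carbon is present from the start, so the unselective double C-methylation of step 11 is avoided, and the bridge comes from ordinary enolate alkylation, not from oxidation of a methyl group. On both points the alternative is better than the chosen plan. Its key step is a reliable ionic condensation, at least the equal of the annulation in certainty.
- Against: A5 has no benzoyl group, so C-benzoylation of ring A would come last, after acetal cleavage, in the presence of the prenyl ether, the labile bridge and the ring B triketone. A6 has several acidic sites and could also close through oxygen or fragment by retro-Claisen cleavage.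
- Comparison: the alternative builds ring B and buys ring A, the reverse of the chosen plan, and leaves the ketone of ring A unsolved. The linear assembly of A6 and the late benzoylation should make it longer.

Alternative 3: The cut is the C1–C2 bond of ring A.
- Forward: base would deprotonate C1 of enol-ether keto ester A8, the carbon between the benzoyl group and the enol ether. The dienolate would attack the ester carbon C2 (intramolecular Claisen condensation), and loss of the alkoxide and enolisation would give A7, which is the same compound as 22.
- In favour: the prenyl group is on O6 before the ring exists, so the oxygen differentiation is equal to that of the chosen plan. Benzoyl, methyl and both free hydroxyls arrive in one step without protecting groups, which saves the four steps from 16 to 22. On step economy after ring formation the alternative is better.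
- Against: A8 needs the prenyl enol ether on one specific carbonyl of a polycarbonyl chain, which is hard to direct. The enol ether is an allyl vinyl ether, open to sigmatropic shift of the prenyl group to carbon on warming and to hydrolysis. The chain offers other closures, among them aldol attack on the benzoyl carbonyl and closure through oxygen.
- Comparison: both plans build ring A from acyclic carbon and fix the prenylation site before aromatisation. The alternative depends on selectivity among several enolisable positions, the annulation has one pericyclic course. The alternative would be shorter only if A8 were easy to make, which is the open question.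

Key step: step 5

Assumption: ring B of 28 is written as one enol tautomer; the other enol forms are the same compound.
Assumption: 10 should be reachable from 8 by the ynolate rearrangement of the Kowalski ester homologation, with the formyl hydrogen as the migrating group; a second access is among the fallbacks.
Remark on the structures: the atom mapping of the annulation was checked and is consistent (C1, C2, C3, C4 of 7 become C6, C3, C2, C1 of ring A; the CH and C–O carbons of 11 become C5 and C4). The ketene–ynol ether adduct is the 4-methyl isomer 4; the methyl reaches C2 only after hydrolysis and re-enolisation. The benzoyl group is introduced before desilylation by an anionic method, because Lewis-acid acylation beside a prenyl ether is unsafe. TIPS = tri(propan-2-yl)silyl.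

## Route

Step 1
Reactants: 1 propanoyl chloride; 2 ethoxyethyne
Product: 4 rac-3-ethoxy-4-methylcyclobut-2-en-1-one, via methylketene 3 (not isolated)
Conditions: Et3N, Et2O, 0 °C to rt, slow addition of 1 to 2 (1.5 equiv)
Reagents that add atoms: none
Why: Dehydrochlorination gives methylketene, which enters the known ketene–ynol ether (2+2) cycloaddition; the nucleophilic CH carbon of 2 bonds to the ketene carbonyl carbon, so ethoxy ends on C3 and methyl on C4. The C4 stereocenter is racemic and is erased in step 2.

Step 2
Reactants: 4 rac-3-ethoxy-4-methylcyclobut-2-en-1-one
Product: 5 3-hydroxy-2-methylcyclobut-2-en-1-one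
Conditions: 2 M HCl, THF, 0 °C to rt
Reagents that add atoms: water, O
Why: Acid hydrolysis of the vinylogous ester (enol ether hydrolysis) gives 2-methylcyclobutane-1,3-dione, which should rest as the more substituted enol with the methyl on the double bond; cold acid avoids the nucleophilic ring opening that such diones suffer in base.

Step 3
Reactants: 5 3-hydroxy-2-methylcyclobut-2-en-1-one; 6 chlorotri(propan-2-yl)silane
Product: 7 2-methyl-3-[tri(propan-2-yl)silyloxy]cyclobut-2-en-1-one
Conditions: Et3N, CH2Cl2, 0 °C to rt; filtration and distillation, no aqueous work-up
Reagents that add atoms: none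
Why: O-silylation of a strongly acidic enol, as for a silyl ester; it should trap the preferred enol, so the ring double bond lies between the methyl-bearing carbon and the oxygen-bearing carbon, and the bulky silyl group slows hydrolysis of the vinylogous silyl ester.

Step 4
Reactants: 8 ethyl formate; 6 chlorotri(propan-2-yl)silane
Product: 11 (ethynyloxy)tri(propan-2-yl)silane, via lithium 2,2-dibromoethenolate 9 (not isolated), via lithium ethynolate 10 (not isolated)
Conditions: CH2Br2, lithium 2,2,6,6-tetramethylpiperidide (2 equiv), THF, −78 °C; n-BuLi, −78 to 0 °C; 6, −78 °C to rt
Reagents that add atoms: dibromomethane, BrCBr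
Why: Ynolate formation as in the Kowalski ester homologation: dibromomethyllithium adds to the formate, the dibromo enolate undergoes bromine–lithium exchange and the carbenoid rearranges with 1,2-shift of hydrogen; the bulky silyl chloride should then silylate the ynolate on oxygen.

Step 5
Reactants: 7 2-methyl-3-[tri(propan-2-yl)silyloxy]cyclobut-2-en-1-one; 11 (ethynyloxy)tri(propan-2-yl)silane
Product: 16 4-methyl-3,5-bis[tri(propan-2-yl)silyloxy]phenol, via vinylketene 12 (not isolated), via vinylcyclobutenone 13 (not isolated), via dienylketene 14 (not isolated), via cyclohexadienone 15 (not isolated)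
Conditions: 11 (1.3 equiv), toluene, 80 °C then 110 °C, sealed tube, argon
Reagents that add atoms: none
Why: Proposed new method: thermal four-electron electrocyclic opening of 7 should give vinylketene 12, whose carbonyl carbon is attacked by the nucleophilic CH carbon of 11 in a stepwise polar (2+2) cycloaddition that forms C5–C6 and C3–C4 and gives 13. A second four-electron opening of 13 should give dienylketene 14, which closes ring A by six-electron disrotatory electrocyclisation (C1–C6) to 15, and tautomerisation gives phenol 16. The closest known reaction type is the Danheiser benzannulation of 3-alkylcyclobutenones with siloxyalkynes; the untested element is the 3-siloxy donor on the cyclobutenone, which should raise the barrier of the first opening without changing its course, since a 3-siloxycyclobutenone (13) opens under these conditions in every such annulation. Ring A is therefore closed by a pericyclic electrocyclisation, not by an ionic condensation. No stereocenter results: the quaternary carbon of 13 is racemic and becomes planar on ring opening. The selectivity needed is the orientation of the ketene–alkyne union, secured by the polarisation of 11, so that the ketene oxygen becomes the only free hydroxyl, para to the methyl group, and both flanking oxygens stay silylated. The excess of 11 should keep the product phenol from being acylated by 12.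

Step 6
Reactants: 16 4-methyl-3,5-bis[tri(propan-2-yl)silyloxy]phenol
Product: 17 2-bromo-4-methyl-3,5-bis[tri(propan-2-yl)silyloxy]phenol
Conditions: NBS (1.0 equiv), CH2Cl2, −78 to 0 °C
Reagents that add atoms: N-bromosuccinimide, O=C1CCC(=O)N1Br
Why: Electrophilic aromatic bromination ortho to the free phenol; the para position is blocked by methyl and the two ortho positions are equivalent, so one monobromide can form.

Step 7
Reactants: 17 2-bromo-4-methyl-3,5-bis[tri(propan-2-yl)silyloxy]phenol; 18 1-bromo-3-methylbut-2-ene
Product: 19 {[4-bromo-2-methyl-5-(3-methylbut-2-en-1-yloxy)-1,3-phenylene]bis(oxy)}bis[tri(propan-2-yl)silane]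
Conditions: K2CO3, acetone, 40 °C
Reagents that add atoms: none
Why: Williamson ether synthesis on the only free phenol; the hindered aryl silyl ethers should survive mild carbonate in acetone, so the prenyl group is placed on O6 alone.

Step 8
Reactants: 19 {[4-bromo-2-methyl-5-(3-methylbut-2-en-1-yloxy)-1,3-phenylene]bis(oxy)}bis[tri(propan-2-yl)silane]
Product: 21 {3-methyl-6-(3-methylbut-2-en-1-yloxy)-2,4-bis[tri(propan-2-yl)silyloxy]phenyl}(phenyl)methanone, via aryllithium 20 (not isolated)
Conditions: n-BuLi, THF, −78 °C; PhCON(OMe)Me, −78 to −20 °C; H2O
Reagents that add atoms: N-methoxy-N-methylbenzamide, CON(C)C(=O)c1ccccc1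
Why: Bromine–lithium exchange followed by Weinreb ketone synthesis; the aryllithium adds once to the amide and the ketone is released only on work-up, and at −78 °C exchange should outrun attack on the allyl ether and migration of the bulky silyl group.

Step 9
Reactants: 21 {3-methyl-6-(3-methylbut-2-en-1-yloxy)-2,4-bis[tri(propan-2-yl)silyloxy]phenyl}(phenyl)methanone
Product: 22 [2,4-dihydroxy-3-methyl-6-(3-methylbut-2-en-1-yloxy)phenyl](phenyl)methanone
Conditions: Bu4NF (2.2 equiv), AcOH (2.2 equiv), THF, 0 °C
Reagents that add atoms: none
Why: Fluoride cleavage of both aryl silyl ethers, buffered so that the phenoxides are protonated at once; the prenyl ether and the ketone are inert to fluoride.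

Step 10
Reactants: 23 benzene-1,3,5-triol; 24 2-methylpropanoyl chloride
Product: 25 2-methyl-1-(2,4,6-trihydroxyphenyl)propan-1-one
Conditions: AlCl3, nitrobenzene, rt to 60 °C; dilute HCl
Reagents that add atoms: none
Why: Friedel–Crafts C-acylation of phloroglucinol; the first acyl group deactivates the ring, so mono-acylation is expected.

Step 11
Reactants: 25 2-methyl-1-(2,4,6-trihydroxyphenyl)propan-1-one
Product: 26 3,5-dihydroxy-6,6-dimethyl-2-(2-methylpropanoyl)cyclohexa-2,4-dien-1-one
Conditions: NaOMe, MeI (2 equiv), MeOH, 0 °C to rt
Reagents that add atoms: iodomethane, CI
Why: Known dearomatising double C-methylation of an acylphloroglucinol polyanion at one ring carbon to the acylfilicinic acid; limiting the methyl iodide and separating mono- and trimethylated material is part of the step.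

Step 12
Reactants: 22 [2,4-dihydroxy-3-methyl-6-(3-methylbut-2-en-1-yloxy)phenyl](phenyl)methanone; 26 3,5-dihydroxy-6,6-dimethyl-2-(2-methylpropanoyl)cyclohexa-2,4-dien-1-one
Product: 28 sarothralin, via ortho-quinone methide 27 (not isolated)
Conditions: DDQ (1.0 equiv, slow addition), 26 (2 equiv), 1,4-dioxane, 10 °C to rt
Reagents that add atoms: none
Why: Oxidative generation of an ortho-quinone methide from an ortho-methylphenol, then Michael addition of a 1,3-dicarbonyl carbon (a cross-dehydrogenative coupling). The methyl is ortho to two hydroxyls and para to the ether oxygen, while the benzoyl group is meta to it, so hydride loss should occur there; the free ring carbon of 26 adds to the methylene of 27 and ring A rearomatises, with no stereocenter formed.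

## Compound list

1 | propanoyl chloride | CCC(Cl)=O | starting material
2 | ethoxyethyne | CCOC#C | starting material
3 | methylketene (prop-1-en-1-one) | CC=C=O | intermediate
4 | rac-3-ethoxy-4-methylcyclobut-2-en-1-one | CCOC1=CC(=O)C1C | intermediate
5 | 3-hydroxy-2-methylcyclobut-2-en-1-one (enol of 2-methylcyclobutane-1,3-dione) | CC1=C(O)CC1=O | intermediate
6 | chlorotri(propan-2-yl)silane | CC(C)[Si](Cl)(C(C)C)C(C)C | starting material
7 | 2-methyl-3-[tri(propan-2-yl)silyloxy]cyclobut-2-en-1-one | CC1=C(O[Si](C(C)C)(C(C)C)C(C)C)CC1=O | intermediate
8 | ethyl formate | CCOC=O | starting material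
9 | lithium 2,2-dibromoethen-1-olate | [Li+].[O-]C=C(Br)Br | intermediate
10 | lithium ethynolate | [Li+].[O-]C#C | intermediate
11 | (ethynyloxy)tri(propan-2-yl)silane | C#CO[Si](C(C)C)(C(C)C)C(C)C | intermediate
12 | 2-methyl-3-[tri(propan-2-yl)silyloxy]buta-1,3-dien-1-one | O=C=C(C)C(=C)O[Si](C(C)C)(C(C)C)C(C)C | intermediate
13 | rac-4-methyl-3-[tri(propan-2-yl)silyloxy]-4-{1-[tri(propan-2-yl)silyloxy]ethenyl}cyclobut-2-en-1-one | O=C1C=C(O[Si](C(C)C)(C(C)C)C(C)C)C1(C)C(=C)O[Si](C(C)C)(C(C)C)C(C)C | intermediate
14 | (3E)-4-methyl-3,5-bis[tri(propan-2-yl)silyloxy]hexa-1,3,5-trien-1-one | O=C=C/C(O[Si](C(C)C)(C(C)C)C(C)C)=C(C)\C(=C)O[Si](C(C)C)(C(C)C)C(C)C | intermediate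
15 | 4-methyl-3,5-bis[tri(propan-2-yl)silyloxy]cyclohexa-2,4-dien-1-one | O=C1C=C(O[Si](C(C)C)(C(C)C)C(C)C)C(C)=C(O[Si](C(C)C)(C(C)C)C(C)C)C1 | intermediate
16 | 4-methyl-3,5-bis[tri(propan-2-yl)silyloxy]phenol | Cc1c(O[Si](C(C)C)(C(C)C)C(C)C)cc(O)cc1O[Si](C(C)C)(C(C)C)C(C)C | intermediate
17 | 2-bromo-4-methyl-3,5-bis[tri(propan-2-yl)silyloxy]phenol | Cc1c(O[Si](C(C)C)(C(C)C)C(C)C)cc(O)c(Br)c1O[Si](C(C)C)(C(C)C)C(C)C | intermediate
18 | 1-bromo-3-methylbut-2-ene | CC(C)=CCBr | starting material
19 | {[4-bromo-2-methyl-5-(3-methylbut-2-en-1-yloxy)-1,3-phenylene]bis(oxy)}bis[tri(propan-2-yl)silane] | CC(C)=CCOc1cc(O[Si](C(C)C)(C(C)C)C(C)C)c(C)c(O[Si](C(C)C)(C(C)C)C(C)C)c1Br | intermediate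
20 | {3-methyl-6-(3-methylbut-2-en-1-yloxy)-2,4-bis[tri(propan-2-yl)silyloxy]phenyl}lithium | [Li]c1c(OCC=C(C)C)cc(O[Si](C(C)C)(C(C)C)C(C)C)c(C)c1O[Si](C(C)C)(C(C)C)C(C)C | intermediate
21 | {3-methyl-6-(3-methylbut-2-en-1-yloxy)-2,4-bis[tri(propan-2-yl)silyloxy]phenyl}(phenyl)methanone | CC(C)=CCOc1cc(O[Si](C(C)C)(C(C)C)C(C)C)c(C)c(O[Si](C(C)C)(C(C)C)C(C)C)c1C(=O)c1ccccc1 | intermediate
22 | [2,4-dihydroxy-3-methyl-6-(3-methylbut-2-en-1-yloxy)phenyl](phenyl)methanone | CC(C)=CCOc1cc(O)c(C)c(O)c1C(=O)c1ccccc1 | intermediate
23 | benzene-1,3,5-triol | Oc1cc(O)cc(O)c1 | starting material
24 | 2-methylpropanoyl chloride | CC(C)C(Cl)=O | starting material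
25 | 2-methyl-1-(2,4,6-trihydroxyphenyl)propan-1-one | CC(C)C(=O)c1c(O)cc(O)cc1O | intermediate
26 | 3,5-dihydroxy-6,6-dimethyl-2-(2-methylpropanoyl)cyclohexa-2,4-dien-1-one | CC(C)C(=O)C1=C(O)C=C(O)C(C)(C)C1=O | intermediate
27 | 4-benzoyl-5-hydroxy-6-methylidene-3-(3-methylbut-2-en-1-yloxy)cyclohexa-2,4-dien-1-one | C=C1C(=O)C=C(OCC=C(C)C)C(C(=O)c2ccccc2)=C1O | intermediate
28 | sarothralin, 4-{[3-benzoyl-2,6-dihydroxy-4-(3-methylbut-2-en-1-yloxy)phenyl]methyl}-3,5-dihydroxy-6,6-dimethyl-2-(2-methylpropanoyl)cyclohexa-2,4-dien-1-one | CC(C)=CCOc1cc(O)c(CC2=C(O)C(C)(C)C(=O)C(C(=O)C(C)C)=C2O)c(O)c1C(=O)c1ccccc1 | target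

## Step count and least certain steps

Total steps: 12. Longest linear sequence: 9 (steps 1, 2, 3, 5, 6, 7, 8, 9, 12).

**Step 5 (key step, proposed as a new variant).** Most likely to go wrong: the first electrocyclic opening may be too slow, because the siloxy donor stabilises 7 as a vinylogous ester. At the temperatures then needed, the terminal ynol ether 11 can isomerise by 1,3-silyl shift or oligomerise, and traces of water hydrolyse 7. Fallback with known chemistry, setting out from 6 and returning at 16: commercial 2-methylbenzene-1,3-diol is silylated on both oxygens with 6 (imidazole, DMF) to [(2-methyl-1,3-phenylene)bis(oxy)]bis[tri(propan-2-yl)silane] F1. Sterically controlled aromatic C–H borylation ([Ir(OMe)(cod)]2, 4,4'-di-tert-butyl-2,2'-bipyridine, B2pin2, 80 °C) should go to the only ring position without an ortho substituent and give 4,4,5,5-tetramethyl-2-{4-methyl-3,5-bis[tri(propan-2-yl)silyloxy]phenyl}-1,3,2-dioxaborolane F2. Oxidation of the C–B bond (NaBO3, THF/H2O) gives 16.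

**Step 12.** Most likely to go wrong: over-oxidation of the newly formed, doubly activated methylene bridge and oxidative consumption of the enol partner while oxidant is still present; attack of the oxidant on the allylic position of the prenyl ether and self-trapping of 27 by unreacted 22 are further risks. Fallback, setting out from 22 and returning at 28: oxidation and C–C bond formation are separated. 22 is oxidised with DDQ in acetic acid in the absence of 26, so that the quinone methide is captured by the solvent as [3-benzoyl-2,6-dihydroxy-4-(3-methylbut-2-en-1-yloxy)phenyl]methyl acetate F3. F3 is then heated with 26 (toluene, 80 °C); loss of acetic acid regenerates 27 under non-oxidising conditions and Michael addition gives 28.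

**Step 8.** Most likely to go wrong: migration of the ortho silyl group from oxygen to carbon in 20 (retro-Brook shift), or slow addition of the hindered aryllithium followed by protonation on work-up. Fallback, setting out from 17 and returning at 21: 17 is O-benzoylated (benzoyl chloride, Et3N, catalytic 4-dimethylaminopyridine) to 2-bromo-4-methyl-3,5-bis[tri(propan-2-yl)silyloxy]phenyl benzoate F4. Bromine–lithium exchange (n-BuLi, THF, −78 °C) triggers a fast intramolecular 1,3 O-to-C benzoyl shift (anionic Fries rearrangement), which should outrun silyl migration, and gives {6-hydroxy-3-methyl-2,4-bis[tri(propan-2-yl)silyloxy]phenyl}(phenyl)methanone F5. Alkylation of its chelated phenol with 18 (K2CO3, acetone) gives 21.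

**Step 4.** Most likely to go wrong: a second addition of the carbenoid to the very electrophilic formate, and silylation of the unhindered ynolate on carbon instead of oxygen. Fallback, setting out from 6 and returning at 10: acetylene is metalated (n-BuLi, THF, −78 °C) to lithium acetylide F6, which is oxidised with lithium tert-butyl peroxide (from tert-butyl hydroperoxide and LiN(SiMe3)2) to 10. Silylation with 6 as in step 4 gives 11.

## Further compounds

F1 | step 5 | [(2-methyl-1,3-phenylene)bis(oxy)]bis[tri(propan-2-yl)silane] | Cc1c(O[Si](C(C)C)(C(C)C)C(C)C)cccc1O[Si](C(C)C)(C(C)C)C(C)C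
F2 | step 5 | 4,4,5,5-tetramethyl-2-{4-methyl-3,5-bis[tri(propan-2-yl)silyloxy]phenyl}-1,3,2-dioxaborolane | Cc1c(O[Si](C(C)C)(C(C)C)C(C)C)cc(B2OC(C)(C)C(C)(C)O2)cc1O[Si](C(C)C)(C(C)C)C(C)C
F3 | step 12 | [3-benzoyl-2,6-dihydroxy-4-(3-methylbut-2-en-1-yloxy)phenyl]methyl acetate | CC(=O)OCc1c(O)cc(OCC=C(C)C)c(C(=O)c2ccccc2)c1O
F4 | step 8 | 2-bromo-4-methyl-3,5-bis[tri(propan-2-yl)silyloxy]phenyl benzoate | Cc1c(O[Si](C(C)C)(C(C)C)C(C)C)cc(OC(=O)c2ccccc2)c(Br)c1O[Si](C(C)C)(C(C)C)C(C)C
F5 | step 8 | {6-hydroxy-3-methyl-2,4-bis[tri(propan-2-yl)silyloxy]phenyl}(phenyl)methanone | O=C(c1ccccc1)c1c(O)cc(O[Si](C(C)C)(C(C)C)C(C)C)c(C)c1O[Si](C(C)C)(C(C)C)C(C)C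
F6 | step 4 | lithium acetylide | [Li]C#C
A1 | alternative 1 | [6-hydroxy-2,4-bis(methoxymethoxy)-3-methylphenyl](phenyl)methanone | O=C(c1ccccc1)c1c(O)cc(OCOC)c(C)c1OCOC
A2 | alternative 1 | 3,5-bis(methoxymethoxy)-4-methyl-2-(trimethylsilyl)phenyl trifluoromethanesulfonate | COCOc1cc(OS(=O)(=O)C(F)(F)F)c([Si](C)(C)C)c(OCOC)c1C
A3 | alternative 1 | 3,5-bis(methoxymethoxy)-4-methyl-1,2-didehydrobenzene | COCOC1=C(C)C(OCOC)=CC#C1
A4 | alternative 1 | benzoic acid | OC(=O)c1ccccc1
A5 | alternative 2 | 4-{[2,6-bis(methoxymethoxy)-4-(3-methylbut-2-en-1-yloxy)phenyl]methyl}-3,5-dihydroxy-6,6-dimethyl-2-(2-methylpropanoyl)cyclohexa-2,4-dien-1-one | CC(C)=CCOc1cc(OCOC)c(CC2=C(O)C(C)(C)C(=O)C(C(=O)C(C)C)=C2O)c(OCOC)c1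
A6 | alternative 2 | rac-methyl 4-{[2,6-bis(methoxymethoxy)-4-(3-methylbut-2-en-1-yloxy)phenyl]methyl}-2,2,8-trimethyl-3,5,7-trioxononanoate | COC(=O)C(C)(C)C(=O)C(Cc1c(OCOC)cc(OCC=C(C)C)cc1OCOC)C(=O)CC(=O)C(C)C
A7 | alternative 3 | [2,4-dihydroxy-3-methyl-6-(3-methylbut-2-en-1-yloxy)phenyl](phenyl)methanone | CC(C)=CCOc1cc(O)c(C)c(O)c1C(=O)c1ccccc1
A8 | alternative 3 | rac-methyl 2-methyl-5-(3-methylbut-2-en-1-yloxy)-3,7-dioxo-7-phenylhept-4-enoate (double-bond geometry not fixed) | COC(=O)C(C)C(=O)C=C(OCC=C(C)C)CC(=O)c1ccccc1
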